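**Retrosynthetic overview**

1. Locants: cyclohexanol C1 (carbinol), C3 (CHBr), C4 (CMeCl); cyclopentane C1' (quaternary, on C1), C2' (CMe2), C3' (CHBr), C4', C5' (CHOH). The plan rests on C2', the gem-dimethyl carbon between the quaternary C1' and the heteroatom-bearing C3': C2' can be a tertiary radical born from an isopropenyl group and C3' an aldehyde carbon.
2. C4–Cl comes from chloride opening (retention) of a C1–O–C4 oxa-bridge; the bridge and C3–Br from bromoetherification of a 4-methylcyclohex-3-en-1-ol; the cyclohexene from ring-closing metathesis; C1 from chelation-controlled allylation of a ketone grown from the C1' ester.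
3. C3'–Br comes from hydrogen-atom-transfer hydrogenation of a C3' alkenyl bromide made from the C3' ketone; the cyclopentane from iron-hydride radical cyclisation of an isopropenyl aldehyde (bond C2'–C3').
4. The acyclic precursor comes from an auxiliary-controlled deconjugative aldol (sets C5') followed by chelate-controlled α-methylation (sets C1').
5. Ring order: cyclopentane (step 8), cyclohexene (step 19), temporary oxa-bridge (step 20, opened in step 21).

Key step: step 8

Remark: alcohol 14 is carried on as its mixture of C3' epimers, because step 9 removes this stereocentre and step 12 sets it again.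

**Step 1**
Reactants: 1 (4S)-4-benzyl-1,3-oxazolidin-2-one; 2 3-methylbut-2-enoyl chloride
Product: 4 (4S)-4-benzyl-3-(3-methylbut-2-enoyl)-1,3-oxazolidin-2-one, via lithium oxazolidinide 3 (not isolated)
Conditions: n-BuLi, THF, −78 °C; then 2, −78 → 0 °C
Reagents that add atoms: none
Why: N-acylation of the lithiated Evans oxazolidinone by an acid chloride is standard and leaves the conjugated alkene untouched.

**Step 2**
Reactants: 5 methyl 3,3-dimethoxypropanoate
Product: 6 3,3-dimethoxypropanal
Conditions: i-Bu2AlH (1.05 equiv), CH2Cl2, −78 °C; then aq. potassium sodium tartrate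
Reagents that add atoms: none
Why: Partial ester reduction, in which the tetrahedral aluminium hemiacetal is stable at −78 °C and releases the aldehyde only on work-up, while the acetal is inert.

**Step 3**
Reactants: 4 (4S)-4-benzyl-3-(3-methylbut-2-enoyl)-1,3-oxazolidin-2-one; 6 3,3-dimethoxypropanal
Product: 8 (4S)-4-benzyl-3-[(2S,3R)-3-hydroxy-5,5-dimethoxy-2-(prop-1-en-2-yl)pentanoyl]-1,3-oxazolidin-2-one, via dibutylboron dienolate 7 (not isolated)
Conditions: n-Bu2BOTf, Et3N, CH2Cl2, −78 → 0 °C; then 6, −78 → 0 °C; pH 7 buffer, MeOH, H2O2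
Reagents that add atoms: none
Why: Evans syn-aldol, in which γ-deprotonation gives the (Z)-dienol borinate that reacts at its α-carbon through a Zimmerman–Traxler chair on the face away from the benzyl group, setting the carbinol centre (3R) and placing the isopropenyl group on C2 (the C2 configuration is not used later).

**Step 4**
Reactants: 8 (4S)-4-benzyl-3-[(2S,3R)-3-hydroxy-5,5-dimethoxy-2-(prop-1-en-2-yl)pentanoyl]-1,3-oxazolidin-2-one
Product: 9 methyl (2S,3R)-3-hydroxy-5,5-dimethoxy-2-(prop-1-en-2-yl)pentanoate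
Conditions: NaOMe (1.1 equiv), MeOH, 0 °C; then H2O
Reagents that add atoms: sodium methoxide, [Na+].[O-]C
Why: Transesterification by methoxide at the exocyclic imide carbonyl releases the auxiliary, and any epimerisation or conjugation at C2 is harmless because step 5 turns C2 into an enolate.

**Step 5**
Reactants: 9 methyl (2S,3R)-3-hydroxy-5,5-dimethoxy-2-(prop-1-en-2-yl)pentanoate
Product: 11 methyl (2S,3R)-3-hydroxy-5,5-dimethoxy-2-methyl-2-(prop-1-en-2-yl)pentanoate, via dilithium dianion 10 (not isolated)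
Conditions: LiN(i-Pr)2 (2.3 equiv), THF, −78 → −20 °C; then MeI, DMPU, −78 → −20 °C; then H2O
Reagents that add atoms: iodomethane, CI
Why: Fráter–Seebach alkylation, in which the lithium-chelated alkoxide–dienolate is methylated at its α-carbon on the face anti to the C3 side chain, so the quaternary centre (2S) forms with methyl anti and isopropenyl syn to the hydroxyl.

**Step 6**
Reactants: 11 methyl (2S,3R)-3-hydroxy-5,5-dimethoxy-2-methyl-2-(prop-1-en-2-yl)pentanoate
Product: 12 methyl (2S,3R)-3-[(tert-butyldimethylsilyl)oxy]-5,5-dimethoxy-2-methyl-2-(prop-1-en-2-yl)pentanoate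
Conditions: TBSOTf, 2,6-lutidine, CH2Cl2, −78 → 0 °C
Reagents that add atoms: tert-butyldimethylsilyl trifluoromethanesulfonate, CC(C)(C)[Si](C)(C)OS(=O)(=O)C(F)(F)F
Why: A silyl triflate with a hindered base silylates the congested secondary alcohol and spares the acetal at low temperature.

**Step 7**
Reactants: 12 methyl (2S,3R)-3-[(tert-butyldimethylsilyl)oxy]-5,5-dimethoxy-2-methyl-2-(prop-1-en-2-yl)pentanoate
Product: 13 methyl (2S,3R)-3-[(tert-butyldimethylsilyl)oxy]-2-methyl-5-oxo-2-(prop-1-en-2-yl)pentanoate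
Conditions: PPTS (0.2 equiv), acetone–H2O (10:1), 50 °C
Reagents that add atoms: water, O
Why: Mild acid-catalysed acetal hydrolysis frees the aldehyde while the hindered secondary silyl ether survives.

**Step 8**
Reactants: 13 methyl (2S,3R)-3-[(tert-butyldimethylsilyl)oxy]-2-methyl-5-oxo-2-(prop-1-en-2-yl)pentanoate
Product: 14 methyl (1S,5R)-5-[(tert-butyldimethylsilyl)oxy]-3-hydroxy-1,2,2-trimethylcyclopentane-1-carboxylate (mixture of C3 epimers; 3S expected to be the main one)
Conditions: Fe(acac)3 (0.5 equiv), PhSiH3 (2.5 equiv), EtOH (0.02 M), 60 °C, argon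
Reagents that add atoms: none
Why: The iron hydride formed from Fe(acac)3 and PhSiH3 transfers a hydrogen atom to the terminal CH2 of the isopropenyl group, which makes the second methyl on C2' and a nucleophilic tertiary radical; this adds to the aldehyde carbon C3' and the alkoxy radical is reduced and protonated in EtOH, the closest known reaction type being the Fe(acac)3/PhSiH3 reductive radical cyclisation of alkenes onto carbonyl groups, shown so far mainly with ketones. The cyclopentane closes in the 5-exo-trig mode (C2' onto C3'), preferred over 6-endo attack at oxygen and helped by the fully substituted C1' (Thorpe–Ingold effect). The new stereocentre C3' is governed by a chair-like Beckwith–Houk transition state with the C5' silyloxy group and the C1' methyl pseudo-equatorial, so the alcohol cis to the silyloxy and ester groups (3S) should be the main epimer. No selectivity at C3' is needed, because step 9 oxidises both epimers to one ketone; what is needed is ring closure ahead of plain reduction of the radical and ahead of β-scission of the alkoxy radical, which the geminal substitution at C1' and the polarity match between tertiary radical and aldehyde are expected to secure. A polar closure (Prins or carbonyl-ene) would bond the terminal alkene carbon and give a six-membered ring, so only the radical mode forms C2'–C3' next to the quaternary C1'.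

**Step 9**
Reactants: 14 methyl (1S,5R)-5-[(tert-butyldimethylsilyl)oxy]-3-hydroxy-1,2,2-trimethylcyclopentane-1-carboxylate (both C3 epimers)
Product: 15 methyl (1S,5R)-5-[(tert-butyldimethylsilyl)oxy]-1,2,2-trimethyl-3-oxocyclopentane-1-carboxylate
Conditions: Dess–Martin periodinane, CH2Cl2, rt
Reagents that add atoms: none
Why: Dess–Martin oxidation of the hindered secondary alcohol converts both C3' epimers into a single ketone.

**Step 10**
Reactants: 15 methyl (1S,5R)-5-[(tert-butyldimethylsilyl)oxy]-1,2,2-trimethyl-3-oxocyclopentane-1-carboxylate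
Product: 17 methyl (1S,5R)-5-[(tert-butyldimethylsilyl)oxy]-1,2,2-trimethyl-3-[(trifluoromethanesulfonyl)oxy]cyclopent-3-ene-1-carboxylate, via potassium enolate 16 (not isolated)
Conditions: KN(SiMe3)2, THF, −78 °C; then Comins' reagent, −78 °C; then H2O
Reagents that add atoms: N-(5-chloropyridin-2-yl)-1,1,1-trifluoro-N-(trifluoromethanesulfonyl)methanesulfonamide (Comins' reagent), O=S(=O)(N(c1ccc(Cl)cn1)S(=O)(=O)C(F)(F)F)C(F)(F)F
Why: Kinetic deprotonation at C4', the only enolisable position, and fast O-triflation at −78 °C give the enol triflate before the β-silyloxy group can be expelled.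

**Step 11**
Reactants: 17 methyl (1S,5R)-5-[(tert-butyldimethylsilyl)oxy]-1,2,2-trimethyl-3-[(trifluoromethanesulfonyl)oxy]cyclopent-3-ene-1-carboxylate
Product: 18 methyl (1S,5R)-3-bromo-5-[(tert-butyldimethylsilyl)oxy]-1,2,2-trimethylcyclopent-3-ene-1-carboxylate
Conditions: Ni(cod)2 (10 mol %), LiBr (3 equiv), N,N-dimethylacetamide–THF, rt
Reagents that add atoms: lithium bromide, [Li+].[Br-]
Why: Nickel-catalysed triflate–halide exchange (oxidative addition of zerovalent nickel into the C–O bond, bromide exchange, reductive elimination) is an established route from enol triflates to alkenyl bromides and tolerates the ester and silyl ether.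

**Step 12**
Reactants: 18 methyl (1S,5R)-3-bromo-5-[(tert-butyldimethylsilyl)oxy]-1,2,2-trimethylcyclopent-3-ene-1-carboxylate
Product: 19 methyl (1S,3S,5R)-3-bromo-5-[(tert-butyldimethylsilyl)oxy]-1,2,2-trimethylcyclopentane-1-carboxylate
Conditions: Mn(dpm)3 (10 mol %), PhSiH3, t-BuOOH, i-PrOH, rt
Reagents that add atoms: none
Why: Manganese-hydride hydrogen-atom-transfer hydrogenation reduces haloalkenes without cleaving the carbon–halogen bond; H• adds to C4' and the α-bromo radical at C3' takes its second hydrogen on the face opposite the C5' silyloxy and C1' ester groups, so bromine ends cis to both (3S).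

**Step 13**
Reactants: 19 methyl (1S,3S,5R)-3-bromo-5-[(tert-butyldimethylsilyl)oxy]-1,2,2-trimethylcyclopentane-1-carboxylate
Product: 20 [(1R,3S,5R)-3-bromo-5-[(tert-butyldimethylsilyl)oxy]-1,2,2-trimethylcyclopentyl]methanol
Conditions: i-Bu2AlH (3 equiv), CH2Cl2, −78 → 0 °C; then aq. potassium sodium tartrate
Reagents that add atoms: none
Why: i-Bu2AlH reduces the hindered ester to the primary alcohol and does not attack the secondary alkyl bromide or the silyl ether.

**Step 14**
Reactants: 20 [(1R,3S,5R)-3-bromo-5-[(tert-butyldimethylsilyl)oxy]-1,2,2-trimethylcyclopentyl]methanol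
Product: 21 (1S,3S,5R)-3-bromo-5-[(tert-butyldimethylsilyl)oxy]-1,2,2-trimethylcyclopentane-1-carbaldehyde
Conditions: Dess–Martin periodinane, CH2Cl2, rt
Reagents that add atoms: none
Why: Dess–Martin oxidation gives an aldehyde that has no α-hydrogen and therefore cannot epimerise.

**Step 15**
Reactants: 21 (1S,3S,5R)-3-bromo-5-[(tert-butyldimethylsilyl)oxy]-1,2,2-trimethylcyclopentane-1-carbaldehyde; 22 4-bromo-2-methylbut-1-ene
Product: 24 1-[(1R,3S,5R)-3-bromo-5-[(tert-butyldimethylsilyl)oxy]-1,2,2-trimethylcyclopentyl]-4-methylpent-4-en-1-ol (both carbinol epimers), via Grignard reagent 23 (not isolated)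
Conditions: Mg, THF, rt (22 gives 23); then 21, THF, −78 → 0 °C; then H2O
Reagents that add atoms: none
Why: Grignard addition to the hindered but reactive aldehyde, in which the carbinol configuration is irrelevant (oxidised in step 16) and the neopentyl secondary bromide is inert to the reagent at low temperature.

**Step 16**
Reactants: 24 1-[(1R,3S,5R)-3-bromo-5-[(tert-butyldimethylsilyl)oxy]-1,2,2-trimethylcyclopentyl]-4-methylpent-4-en-1-ol
Product: 25 1-[(1S,3S,5R)-3-bromo-5-[(tert-butyldimethylsilyl)oxy]-1,2,2-trimethylcyclopentyl]-4-methylpent-4-en-1-one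
Conditions: Dess–Martin periodinane, CH2Cl2, rt
Reagents that add atoms: none
Why: Dess–Martin oxidation of the secondary alcohol gives the ketone that carries C1 and the C4–C6 arm of the future cyclohexane.

**Step 17**
Reactants: 25 1-[(1S,3S,5R)-3-bromo-5-[(tert-butyldimethylsilyl)oxy]-1,2,2-trimethylcyclopentyl]-4-methylpent-4-en-1-one
Product: 26 1-[(1S,3S,5R)-3-bromo-5-hydroxy-1,2,2-trimethylcyclopentyl]-4-methylpent-4-en-1-one
Conditions: HF·pyridine, THF, 0 °C → rt
Reagents that add atoms: none
Why: Acidic fluoride desilylation frees the C5' hydroxyl without the retro-aldol cleavage that a basic fluoride source could start in this β-hydroxy ketone.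

**Step 18**
Reactants: 26 1-[(1S,3S,5R)-3-bromo-5-hydroxy-1,2,2-trimethylcyclopentyl]-4-methylpent-4-en-1-one; 27 allylmagnesium bromide
Product: 29 (4R)-4-[(1S,3S,5R)-3-bromo-5-hydroxy-1,2,2-trimethylcyclopentyl]-7-methylocta-1,7-dien-4-ol, via bromomagnesium alkoxide 28 (not isolated)
Conditions: 27 (3 equiv), THF, −78 °C; then H2O
Reagents that add atoms: none
Why: Chelation-controlled Grignard addition, in which the first equivalent makes the C5' bromomagnesium alkoxide that binds the ketone oxygen in a six-membered chelate cis-fused to the cyclopentane, and allyl then adds on the chelate face flanked by the C1' methyl and not on the face blocked by C2' and its methyl, setting C1 (R).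

**Step 19**
Reactants: 29 (4R)-4-[(1S,3S,5R)-3-bromo-5-hydroxy-1,2,2-trimethylcyclopentyl]-7-methylocta-1,7-dien-4-ol
Product: 30 (1R)-1-[(1S,3S,5R)-3-bromo-5-hydroxy-1,2,2-trimethylcyclopentyl]-4-methylcyclohex-3-en-1-ol
Conditions: second-generation Grubbs catalyst (5 mol %), CH2Cl2, 40 °C
Reagents that add atoms: none
Why: Ring-closing metathesis of the allyl group with the 1,1-disubstituted alkene closes the cyclohexene with the methyl on C4 and loses ethene.

**Step 20**
Reactants: 30 (1R)-1-[(1S,3S,5R)-3-bromo-5-hydroxy-1,2,2-trimethylcyclopentyl]-4-methylcyclohex-3-en-1-ol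
Product: 31 (1R,2S,4S)-4-bromo-2-[(1S,2S,4R)-2-bromo-1-methyl-7-oxabicyclo[2.2.1]heptan-4-yl]-2,3,3-trimethylcyclopentan-1-ol
Conditions: N-bromosuccinimide (1.05 equiv), CH2Cl2, 0 °C, dark
Reagents that add atoms: N-bromosuccinimide, O=C1CCC(=O)N1Br
Why: Bromoetherification, in which the tertiary C1 hydroxyl opens the bromonium ion transannularly at the tertiary C4 (as terpinen-4-ol-type alcohols close to 1,4-cineole skeletons), so oxygen binds C4 on the hydroxyl face and bromine binds C3 on the opposite face (3S in the cyclohexane numbering).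

**Step 21**
Reactants: 31 (1R,2S,4S)-4-bromo-2-[(1S,2S,4R)-2-bromo-1-methyl-7-oxabicyclo[2.2.1]heptan-4-yl]-2,3,3-trimethylcyclopentan-1-ol
Product: 34 (1R,3S,4S)-3-bromo-1-[(1S,3S,5R)-3-bromo-5-hydroxy-1,2,2-trimethylcyclopentyl]-4-chloro-4-methylcyclohexan-1-ol, via dichloroboryl ether 32 (not isolated), via cyclic chloroborate 33 (not isolated)
Conditions: BCl3 (2.2 equiv), CH2Cl2, −78 → −40 °C; then H2O (pH 7 buffer)
Reagents that add atoms: boron trichloride, ClB(Cl)Cl
Why: Proposed new method: BCl3 first turns the C5' hydroxyl into an O–BCl2 group whose boron binds the nearby bridge oxygen in a six-membered ring; the C4–O bond then ionises with help from the antiperiplanar C3 bromine (bromonium ion on the lower face) and chloride passes from boron to C4 on the face the oxygen leaves (retention), while C1–O stays inside the dioxaborinane; the closest known reactions are BCl3 cleavage of tertiary and bridged bicyclic ethers to alkyl chlorides and retentive substitution of trans-β-bromo alcohols through bromonium ions.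

**Compound list**

1 | (4S)-4-benzyl-1,3-oxazolidin-2-one | O=C1N[C@@H](Cc2ccccc2)CO1 | starting material
2 | 3-methylbut-2-enoyl chloride | CC(C)=CC(Cl)=O | starting material
3 | lithium (4S)-4-benzyl-2-oxo-1,3-oxazolidin-3-ide | [Li+].O=C1[N-][C@@H](Cc2ccccc2)CO1 | intermediate
4 | (4S)-4-benzyl-3-(3-methylbut-2-enoyl)-1,3-oxazolidin-2-one | CC(C)=CC(=O)N1[C@@H](Cc2ccccc2)COC1=O | intermediate
5 | methyl 3,3-dimethoxypropanoate | COC(CC(=O)OC)OC | starting material
6 | 3,3-dimethoxypropanal | COC(CC=O)OC | intermediate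
7 | (4S)-4-benzyl-3-[(1Z)-1-[(dibutylboranyl)oxy]-3-methylbuta-1,3-dien-1-yl]-1,3-oxazolidin-2-one | C=C(C)/C=C(\OB(CCCC)CCCC)N1[C@@H](Cc2ccccc2)COC1=O | intermediate
8 | (4S)-4-benzyl-3-[(2S,3R)-3-hydroxy-5,5-dimethoxy-2-(prop-1-en-2-yl)pentanoyl]-1,3-oxazolidin-2-one | COC(OC)C[C@@H](O)[C@H](C(C)=C)C(=O)N1[C@@H](Cc2ccccc2)COC1=O | intermediate
9 | methyl (2S,3R)-3-hydroxy-5,5-dimethoxy-2-(prop-1-en-2-yl)pentanoate | COC(OC)C[C@@H](O)[C@H](C(C)=C)C(=O)OC | intermediate
10 | dilithium alkoxide–dienolate of 9 (C3 alkoxide, ester enolate conjugated with the isopropenyl group) | [Li+].[Li+].COC(OC)C[C@@H]([O-])C(C(C)=C)=C([O-])OC | intermediate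
11 | methyl (2S,3R)-3-hydroxy-5,5-dimethoxy-2-methyl-2-(prop-1-en-2-yl)pentanoate | COC(OC)C[C@@H](O)[C@](C)(C(C)=C)C(=O)OC | intermediate
12 | methyl (2S,3R)-3-[(tert-butyldimethylsilyl)oxy]-5,5-dimethoxy-2-methyl-2-(prop-1-en-2-yl)pentanoate | COC(OC)C[C@@H](O[Si](C)(C)C(C)(C)C)[C@](C)(C(C)=C)C(=O)OC | intermediate
13 | methyl (2S,3R)-3-[(tert-butyldimethylsilyl)oxy]-2-methyl-5-oxo-2-(prop-1-en-2-yl)pentanoate | O=CC[C@@H](O[Si](C)(C)C(C)(C)C)[C@](C)(C(C)=C)C(=O)OC | intermediate
14 | methyl (1S,5R)-5-[(tert-butyldimethylsilyl)oxy]-3-hydroxy-1,2,2-trimethylcyclopentane-1-carboxylate, mixture of (3S) and (3R) epimers, (3S) expected to be the main one | CC1(C)C(O)C[C@@H](O[Si](C)(C)C(C)(C)C)[C@@]1(C)C(=O)OC | intermediate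
15 | methyl (1S,5R)-5-[(tert-butyldimethylsilyl)oxy]-1,2,2-trimethyl-3-oxocyclopentane-1-carboxylate | CC1(C)C(=O)C[C@@H](O[Si](C)(C)C(C)(C)C)[C@@]1(C)C(=O)OC | intermediate
16 | potassium enolate of 15 (C3–O enolate, C3=C4 double bond) | [K+].CC1(C)C([O-])=C[C@@H](O[Si](C)(C)C(C)(C)C)[C@@]1(C)C(=O)OC | intermediate
17 | methyl (1S,5R)-5-[(tert-butyldimethylsilyl)oxy]-1,2,2-trimethyl-3-[(trifluoromethanesulfonyl)oxy]cyclopent-3-ene-1-carboxylate | CC1(C)C(OS(=O)(=O)C(F)(F)F)=C[C@@H](O[Si](C)(C)C(C)(C)C)[C@@]1(C)C(=O)OC | intermediate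
18 | methyl (1S,5R)-3-bromo-5-[(tert-butyldimethylsilyl)oxy]-1,2,2-trimethylcyclopent-3-ene-1-carboxylate | CC1(C)C(Br)=C[C@@H](O[Si](C)(C)C(C)(C)C)[C@@]1(C)C(=O)OC | intermediate
19 | methyl (1S,3S,5R)-3-bromo-5-[(tert-butyldimethylsilyl)oxy]-1,2,2-trimethylcyclopentane-1-carboxylate | CC1(C)[C@@H](Br)C[C@@H](O[Si](C)(C)C(C)(C)C)[C@@]1(C)C(=O)OC | intermediate
20 | [(1R,3S,5R)-3-bromo-5-[(tert-butyldimethylsilyl)oxy]-1,2,2-trimethylcyclopentyl]methanol | CC1(C)[C@@H](Br)C[C@@H](O[Si](C)(C)C(C)(C)C)[C@@]1(C)CO | intermediate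
21 | (1S,3S,5R)-3-bromo-5-[(tert-butyldimethylsilyl)oxy]-1,2,2-trimethylcyclopentane-1-carbaldehyde | CC1(C)[C@@H](Br)C[C@@H](O[Si](C)(C)C(C)(C)C)[C@@]1(C)C=O | intermediate
22 | 4-bromo-2-methylbut-1-ene | C=C(C)CCBr | starting material
23 | (3-methylbut-3-en-1-yl)magnesium bromide | C=C(C)CC[Mg]Br | intermediate
24 | 1-[(1R,3S,5R)-3-bromo-5-[(tert-butyldimethylsilyl)oxy]-1,2,2-trimethylcyclopentyl]-4-methylpent-4-en-1-ol, both carbinol epimers | CC1(C)[C@@H](Br)C[C@@H](O[Si](C)(C)C(C)(C)C)[C@@]1(C)C(O)CCC(C)=C | intermediate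
25 | 1-[(1S,3S,5R)-3-bromo-5-[(tert-butyldimethylsilyl)oxy]-1,2,2-trimethylcyclopentyl]-4-methylpent-4-en-1-one | CC1(C)[C@@H](Br)C[C@@H](O[Si](C)(C)C(C)(C)C)[C@@]1(C)C(=O)CCC(C)=C | intermediate
26 | 1-[(1S,3S,5R)-3-bromo-5-hydroxy-1,2,2-trimethylcyclopentyl]-4-methylpent-4-en-1-one | CC1(C)[C@@H](Br)C[C@@H](O)[C@@]1(C)C(=O)CCC(C)=C | intermediate
27 | allylmagnesium bromide | C=CC[Mg]Br | starting material
28 | bromomagnesium alkoxide of 26 (O–MgBr on C5' of the cyclopentane) | CC1(C)[C@@H](Br)C[C@@H](O[Mg]Br)[C@@]1(C)C(=O)CCC(C)=C | intermediate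
29 | (4R)-4-[(1S,3S,5R)-3-bromo-5-hydroxy-1,2,2-trimethylcyclopentyl]-7-methylocta-1,7-dien-4-ol | CC1(C)[C@@H](Br)C[C@@H](O)[C@@]1(C)[C@](O)(CC=C)CCC(C)=C | intermediate
30 | (1R)-1-[(1S,3S,5R)-3-bromo-5-hydroxy-1,2,2-trimethylcyclopentyl]-4-methylcyclohex-3-en-1-ol | CC1(C)[C@@H](Br)C[C@@H](O)[C@@]1(C)[C@@]1(O)CCC(C)=CC1 | intermediate
31 | (1R,2S,4S)-4-bromo-2-[(1S,2S,4R)-2-bromo-1-methyl-7-oxabicyclo[2.2.1]heptan-4-yl]-2,3,3-trimethylcyclopentan-1-ol | CC1(C)[C@@H](Br)C[C@@H](O)[C@@]1(C)[C@@]1(O2)CC[C@@]2(C)[C@@H](Br)C1 | intermediate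
32 | O-dichloroboryl derivative of 31 (BCl2 on the cyclopentanol oxygen) | CC1(C)[C@@H](Br)C[C@@H](OB(Cl)Cl)[C@@]1(C)[C@@]1(O2)CC[C@@]2(C)[C@@H](Br)C1 | intermediate
33 | cyclic chloroborate of 34 (2-chloro-1,3,2-dioxaborinane joining the C5' and C1 oxygens) | CC1(C)[C@@H](Br)C[C@@H](O2)[C@@]1(C)[C@@]1(OB2Cl)CC[C@](C)(Cl)[C@@H](Br)C1 | intermediate
34 | (1R,3S,4S)-3-bromo-1-[(1S,3S,5R)-3-bromo-5-hydroxy-1,2,2-trimethylcyclopentyl]-4-chloro-4-methylcyclohexan-1-ol | CC1(C)[C@@H](Br)C[C@@H](O)[C@@]1(C)[C@@]1(O)CC[C@](C)(Cl)[C@@H](Br)C1 | target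

**Step count**

Total: 21 steps. Longest linear sequence: 20 steps (steps 1 and 3 to 21, from 1 to 34); step 2 is a one-step side branch.

**Steps most likely to fail**

Step 21 (carries the label). What may go wrong: the Lewis acid may ionise the other bridgehead bond (C1–O), followed by chloride capture at C1 or a 1,2-shift from the quaternary C1'; or the bromonium ion may give up Br+ and return the alkene. The fallback uses known chemistry, sets out from 30 and comes back at 34. Both hydroxyls of 30 are silylated (Et3SiOTf, 2,6-lutidine, CH2Cl2) to give the bis(triethylsilyl) ether of 30 F1. Markovnikov anti-bromochlorination of the trisubstituted alkene (N-bromosuccinimide, Et4NCl, CH2Cl2, −40 °C) gives the bis(triethylsilyl) ether of 34 F2. The pseudo-axial silyloxy group on C1 is expected to keep bromine off the upper face at C3, so that the lower-face bromonium ion is opened by chloride at the tertiary C4; the trans-diaxial isomer would be removed by chromatography. HF·pyridine in THF then cleaves both silyl ethers and gives 34.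

Step 8 (key step). What may go wrong: the tertiary radical may be reduced to an isopropyl group, or the cyclised alkoxy radical may reopen by β-scission before it is reduced, so that ring closure does not compete. The fallback sets out from 12 and comes back at 14. Cobalt-mediated hydrogen-atom-transfer hydrobromination of the isopropenyl group (Co(acac)2, t-BuOOH, Et3SiH, TsBr) gives the tertiary bromide methyl (2S,3R)-2-(2-bromopropan-2-yl)-3-[(tert-butyldimethylsilyl)oxy]-5,5-dimethoxy-2-methylpentanoate F3. Acetal hydrolysis as in step 7 gives the bromo aldehyde methyl (2S,3R)-2-(2-bromopropan-2-yl)-3-[(tert-butyldimethylsilyl)oxy]-2-methyl-5-oxopentanoate F4. Slow addition of n-Bu3SnH with AIBN in benzene at 80 °C abstracts bromine; the same tertiary radical closes 5-exo onto the aldehyde and the alkoxy radical is trapped at once by the tin hydride, giving 14.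

Step 12. What may go wrong: hydrogen-atom transfer to the bromine-bearing carbon followed by loss of a bromine atom (net hydrodebromination), or sluggish transfer to the hindered trisubstituted alkene. The fallback sets out from 15 and comes back at 19. Condensation with hydrazine hydrate (EtOH, cat. AcOH) gives the hydrazone methyl (1S,5R)-5-[(tert-butyldimethylsilyl)oxy]-3-hydrazinylidene-1,2,2-trimethylcyclopentane-1-carboxylate F5. Oxidative bromination with CuBr2 and LiOt-Bu in THF, with loss of N2, gives the geminal dibromide methyl (1S,5R)-3,3-dibromo-5-[(tert-butyldimethylsilyl)oxy]-1,2,2-trimethylcyclopentane-1-carboxylate F6. One equivalent of n-Bu3SnH with AIBN removes one bromine through the same α-bromo radical, which takes hydrogen on the face opposite the silyloxy and ester groups and gives 19.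

**Further compounds**

F1 | step 21 | bis(triethylsilyl) ether of 30 (both hydroxyls silylated, configuration as in 30) | CC1(C)[C@@H](Br)C[C@@H](O[Si](CC)(CC)CC)[C@@]1(C)[C@@]1(O[Si](CC)(CC)CC)CCC(C)=CC1
F2 | step 21 | bis(triethylsilyl) ether of 34 (both hydroxyls silylated, configuration as in 34) | CC1(C)[C@@H](Br)C[C@@H](O[Si](CC)(CC)CC)[C@@]1(C)[C@@]1(O[Si](CC)(CC)CC)CC[C@](C)(Cl)[C@@H](Br)C1
F3 | step 8 | methyl (2S,3R)-2-(2-bromopropan-2-yl)-3-[(tert-butyldimethylsilyl)oxy]-5,5-dimethoxy-2-methylpentanoate | COC(OC)C[C@@H](O[Si](C)(C)C(C)(C)C)[C@](C)(C(C)(C)Br)C(=O)OC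
F4 | step 8 | methyl (2S,3R)-2-(2-bromopropan-2-yl)-3-[(tert-butyldimethylsilyl)oxy]-2-methyl-5-oxopentanoate | O=CC[C@@H](O[Si](C)(C)C(C)(C)C)[C@](C)(C(C)(C)Br)C(=O)OC
F5 | step 12 | methyl (1S,5R)-5-[(tert-butyldimethylsilyl)oxy]-3-hydrazinylidene-1,2,2-trimethylcyclopentane-1-carboxylate | CC1(C)C(=NN)C[C@@H](O[Si](C)(C)C(C)(C)C)[C@@]1(C)C(=O)OC
F6 | step 12 | methyl (1S,5R)-3,3-dibromo-5-[(tert-butyldimethylsilyl)oxy]-1,2,2-trimethylcyclopentane-1-carboxylate | CC1(C)C(Br)(Br)C[C@@H](O[Si](C)(C)C(C)(C)C)[C@@]1(C)C(=O)OC
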